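**Retrosynthetic overview**
1. Target ⇐ PMB ether of the macrocycle ⇐ ring-closing metathesis at C4=C5; the nine-membered oxa-bridged ring (ten-membered carbocycle) is closed last.
2. Metathesis triene ⇐ Mitsunobu esterification with isobutyric acid (inversion at C8) ⇐ zinc Barbier allylation forming C7–C8 between a furanone aldehyde and a 3-(bromomethyl)butenolide; this coupling delivers the trans α-methylene lactone.
3. Furanone aldehyde ⇐ prenyl ozonolysis ⇐ α'-hydroxy ynone cyclisation ⇐ Weinreb amide (C10 from (R)-lactic acid by dioxolanone alkylation) + 2-substituted enyne (Sonogashira).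
4. Bromomethylbutenolide ⇐ ring-closing metathesis of the 2-(bromomethyl)acrylate of (S)-hexa-1,4-dien-3-ol (Sharpless kinetic resolution sets C6).
5. Ring order: 3(2H)-furanone and butenolide are built separately, the butenolide becomes the α-methylene lactone in the coupling, the macrocycle is formed last.

Assumption: locants C1–C15 follow germacrane numbering (C1 furanone carbonyl, C2=C3 furanone alkene, C4=C5 ring alkene, C6 lactone carbinol, C7, C8 ester carbinol, C9, C10 quaternary carbon, C11–C13 methylene lactone, C14 methyl, C15 hydroxymethyl); the target is (4Z,6R,7R,8R,10S).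

Steps 1–3 make the enyne (fragment A), steps 4–9 the furanone aldehyde (fragment B), steps 10–13 the butenolide (fragment C), steps 14–17 join the fragments and finish.

Step 1
Reactants: 1 4-methoxybenzyl alcohol; 2 2,3-dibromoprop-1-ene
Product: 3 1-{[(2-bromoprop-2-en-1-yl)oxy]methyl}-4-methoxybenzene
Conditions: 50% aq NaOH, Bu4NHSO4 (5 mol%), toluene, rt
Reagents that add atoms: none
Why: Phase-transfer Williamson etherification; the alkoxide displaces only the allylic bromide (SN2), the vinylic bromide is inert, and no stereocentre is involved.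

Step 2
Reactants: 3 1-{[(2-bromoprop-2-en-1-yl)oxy]methyl}-4-methoxybenzene; 4 ethynyltrimethylsilane
Product: 5 trimethyl(3-{[(4-methoxyphenyl)methoxy]methyl}but-3-en-1-yn-1-yl)silane
Conditions: PdCl2(PPh3)2 (3 mol%), CuI (6 mol%), iPr2NH, THF, 40 °C
Reagents that add atoms: none
Why: Sonogashira coupling of the 2-bromoalkene with the terminal alkyne builds the C3–C4 bond of the 2-substituted 1,3-enyne; the PMB ether is inert.

Step 3
Reactants: 5 trimethyl(3-{[(4-methoxyphenyl)methoxy]methyl}but-3-en-1-yn-1-yl)silane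
Product: 6 1-methoxy-4-{[(2-methylidenebut-3-yn-1-yl)oxy]methyl}benzene
Conditions: K2CO3 (0.2 equiv), MeOH, rt
Reagents that add atoms: none
Why: Base-catalysed protodesilylation (methanolysis of the alkynyl–silicon bond) frees the terminal alkyne and touches nothing else.

Step 4
Reactants: 7 (R)-lactic acid; 8 pivalaldehyde
Product: 9 (2R,5R)-2-tert-butyl-5-methyl-1,3-dioxolan-4-one (tert-butyl and methyl cis)
Conditions: TsOH·H2O (cat.), H2SO4 (cat.), pentane, reflux, Dean–Stark; recrystallised at −78 °C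
Reagents that add atoms: none
Why: Acid-catalysed acetalisation (self-regeneration-of-stereocentres template); the thermodynamically favoured cis acetal sets the new acetal centre as 2R relative to the lactate centre, and crystallisation removes the trans isomer.

Step 5
Reactants: 9 (2R,5R)-2-tert-butyl-5-methyl-1,3-dioxolan-4-one; 10 1-bromo-3-methylbut-2-ene (prenyl bromide)
Product: 12 (2R,5S)-2-tert-butyl-5-methyl-5-(3-methylbut-2-en-1-yl)-1,3-dioxolan-4-one, via lithium enolate 11 (not isolated)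
Conditions: LiN(iPr)2, THF, −78 °C; then 10, −78 → −30 °C
Reagents that add atoms: none
Why: Diastereoselective enolate alkylation; the prenyl bromide attacks the planar enolate anti to the tert-butyl group and so takes the place of the former hydrogen, which fixes the quaternary carbon (C10) as S.

Step 6
Reactants: 12 (2R,5S)-2-tert-butyl-5-methyl-5-(3-methylbut-2-en-1-yl)-1,3-dioxolan-4-one
Product: 13 (2S)-2-hydroxy-N-methoxy-N,2,5-trimethylhex-4-enamide
Conditions: Me(MeO)NH·HCl, iPrMgCl, THF, −20 °C; then 12, −20 → 0 °C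
Reagents that add atoms: N,O-dimethylhydroxylamine hydrochloride (CNOC.Cl)
Why: Weinreb amide formation by aminolysis of the acylal lactone with the magnesium amide; the ring opens with loss of pivalaldehyde and the quaternary centre is not touched.

Step 7
Reactants: 13 (2S)-2-hydroxy-N-methoxy-N,2,5-trimethylhex-4-enamide; 6 1-methoxy-4-{[(2-methylidenebut-3-yn-1-yl)oxy]methyl}benzene
Product: 15 (6S)-6-hydroxy-1-[(4-methoxyphenyl)methoxy]-6,9-dimethyl-2-methylidenedec-8-en-3-yn-5-one, via lithium acetylide 14 (not isolated)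
Conditions: 6 (2.6 equiv), n-BuLi (2.5 equiv), THF, −78 °C; then 13, −78 → −20 °C; cold 1 M HCl
Reagents that add atoms: none
Why: Weinreb ketone synthesis; the chelated tetrahedral adduct stops the acetylide at single addition, the excess acetylide only deprotonates the tertiary hydroxyl, and the acidic quench keeps the liberated amine off the ynone.

Step 8
Reactants: 15 (6S)-6-hydroxy-1-[(4-methoxyphenyl)methoxy]-6,9-dimethyl-2-methylidenedec-8-en-3-yn-5-one
Product: 16 (2S)-5-{3-[(4-methoxyphenyl)methoxy]prop-1-en-2-yl}-2-methyl-2-(3-methylbut-2-en-1-yl)furan-3(2H)-one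
Conditions: Et2NH (1.5 equiv), EtOH, rt
Reagents that add atoms: none
Why: Amine-mediated oxa-Michael cyclisation of the α'-hydroxy ynone (conjugate addition of Et2NH, then addition–elimination by the tertiary hydroxyl) gives the 3(2H)-furanone with C10 unchanged.

Step 9
Reactants: 16 (2S)-5-{3-[(4-methoxyphenyl)methoxy]prop-1-en-2-yl}-2-methyl-2-(3-methylbut-2-en-1-yl)furan-3(2H)-one
Product: 18 2-[(2S)-5-{3-[(4-methoxyphenyl)methoxy]prop-1-en-2-yl}-2-methyl-3-oxo-2,3-dihydrofuran-2-yl]acetaldehyde, via ozonide 17 (not isolated)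
Conditions: O3 (1.0 equiv), CH2Cl2, −78 °C; then Me2S, −78 °C → rt; used at once
Reagents that add atoms: ozone (O=[O+][O-])
Why: Chemoselective ozonolysis; the electron-rich trisubstituted prenyl alkene reacts much faster than the electron-poor cross-conjugated dienone and the anisyl ring, and reductive work-up gives the C8 aldehyde.

Step 10
Reactants: 19 (E)-but-2-enal (crotonaldehyde); 20 vinylmagnesium bromide
Product: 21 rac-(4E)-hexa-1,4-dien-3-ol
Conditions: THF, −78 → 0 °C; aq NH4Cl
Reagents that add atoms: none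
Why: Grignard 1,2-addition to the enal gives the bis-allylic carbinol as a racemate.

Step 11
Reactants: 21 rac-(4E)-hexa-1,4-dien-3-ol
Product: 22 (3S,4E)-hexa-1,4-dien-3-ol
Conditions: Ti(OiPr)4 (0.2 equiv), D-(−)-diisopropyl tartrate (0.3 equiv), t-BuOOH (0.6 equiv), 4 Å molecular sieves, CH2Cl2, −20 °C, stopped near 55% conversion
Reagents that add atoms: none
Why: Sharpless kinetic resolution; with the D-(−)-tartrate the (3R)-enantiomer is epoxidised quickly at its propenyl group, while the (3S)-enantiomer (matched only at its slow terminal vinyl group) is recovered and carries the future C6 configuration.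

Step 12
Reactants: 22 (3S,4E)-hexa-1,4-dien-3-ol; 23 2-(bromomethyl)prop-2-enoic acid
Product: 25 (3S,4E)-hexa-1,4-dien-3-yl 2-(bromomethyl)prop-2-enoate, via acyl bromide 24 (not isolated)
Conditions: 23, (COBr)2, DMF (cat.), CH2Cl2, 0 °C → rt; then 22, 2,6-lutidine, CH2Cl2, −40 → 0 °C
Reagents that add atoms: none
Why: O-acylation through the acyl bromide; the hindered base does not attack the bromomethyl acrylate, no halide scrambling is possible, and the carbinol configuration is retained.

Step 13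
Reactants: 25 (3S,4E)-hexa-1,4-dien-3-yl 2-(bromomethyl)prop-2-enoate
Product: 26 (5R)-3-(bromomethyl)-5-[(1E)-prop-1-en-1-yl]furan-2(5H)-one
Conditions: second-generation Grubbs catalyst (5 mol%), CH2Cl2 (5 mM), 40 °C
Reagents that add atoms: none
Why: Ring-closing metathesis; the catalyst loads on the monosubstituted vinyl group and closes onto the acrylate alkene to give the butenolide, the less reactive propenyl group is left as a spectator, and the stereocentre is untouched.

Step 14
Reactants: 18 2-[(2S)-5-{3-[(4-methoxyphenyl)methoxy]prop-1-en-2-yl}-2-methyl-3-oxo-2,3-dihydrofuran-2-yl]acetaldehyde; 26 (5R)-3-(bromomethyl)-5-[(1E)-prop-1-en-1-yl]furan-2(5H)-one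
Product: 28 (4R,5R)-4-[(1S)-1-hydroxy-2-[(2S)-5-{3-[(4-methoxyphenyl)methoxy]prop-1-en-2-yl}-2-methyl-3-oxo-2,3-dihydrofuran-2-yl]ethyl]-3-methylidene-5-[(1E)-prop-1-en-1-yl]oxolan-2-one, via allylzinc bromide 27 (not isolated)
Conditions: Zn dust, THF/sat. aq NH4Cl (4:1), 0 °C → rt
Reagents that add atoms: none
Why: Zinc Barbier allylation with allylic transposition; the aldehyde adds to the ring carbon anti to the propenyl group (C7, trans lactone), and a closed Zimmerman–Traxler chair with the ring-locked E-type allylzinc and an equatorial aldehyde chain sets C8 as S, while the mildly acidic medium spares the β-oxygenated aldehyde.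

Step 15
Reactants: 28 (4R,5R)-4-[(1S)-1-hydroxy-2-[(2S)-5-{3-[(4-methoxyphenyl)methoxy]prop-1-en-2-yl}-2-methyl-3-oxo-2,3-dihydrofuran-2-yl]ethyl]-3-methylidene-5-[(1E)-prop-1-en-1-yl]oxolan-2-one; 29 2-methylpropanoic acid (isobutyric acid)
Product: 30 (1R)-2-[(2S)-5-{3-[(4-methoxyphenyl)methoxy]prop-1-en-2-yl}-2-methyl-3-oxo-2,3-dihydrofuran-2-yl]-1-[(2R,3R)-4-methylidene-5-oxo-2-[(1E)-prop-1-en-1-yl]oxolan-3-yl]ethyl 2-methylpropanoate
Conditions: PPh3, DIAD, toluene, 0 °C → rt
Reagents that add atoms: none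
Why: Mitsunobu esterification; SN2 displacement of the activated hydroxyl by isobutyrate inverts C8 from S to R and installs the ester in the same operation.

Step 16
Reactants: 30 (1R)-2-[(2S)-5-{3-[(4-methoxyphenyl)methoxy]prop-1-en-2-yl}-2-methyl-3-oxo-2,3-dihydrofuran-2-yl]-1-[(2R,3R)-4-methylidene-5-oxo-2-[(1E)-prop-1-en-1-yl]oxolan-3-yl]ethyl 2-methylpropanoate
Product: 31 [(2Z,4R,8R,9R,11S)-2-{[(4-methoxyphenyl)methoxy]methyl}-11-methyl-7-methylidene-6,12-dioxo-5,14-dioxatricyclo[9.2.1.0(4,8)]tetradeca-1(13),2-dien-9-yl] 2-methylpropanoate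
Conditions: second-generation Hoveyda–Grubbs catalyst (2 × 10 mol%), toluene (1 mM), 90 °C, argon sparge
Reagents that add atoms: none
Why: Ring-closing metathesis; the carbene formed at the propenyl carbon (C5) closes onto the 1,1-disubstituted C4 alkene with loss of propene, the nine-membered ring allows only the cis-in-ring (Z) trisubstituted alkene, and high dilution suppresses dimers.

Step 17
Reactants: 31 [(2Z,4R,8R,9R,11S)-2-{[(4-methoxyphenyl)methoxy]methyl}-11-methyl-7-methylidene-6,12-dioxo-5,14-dioxatricyclo[9.2.1.0(4,8)]tetradeca-1(13),2-dien-9-yl] 2-methylpropanoate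
Product: 32 [(2Z,4R,8R,9R,11S)-2-(hydroxymethyl)-11-methyl-7-methylidene-6,12-dioxo-5,14-dioxatricyclo[9.2.1.0(4,8)]tetradeca-1(13),2-dien-9-yl] 2-methylpropanoate (target)
Conditions: DDQ, CH2Cl2/pH 7 phosphate buffer (10:1), 0 °C → rt
Reagents that add atoms: none
Why: Oxidative PMB ether cleavage (benzylic hydride abstraction by DDQ, then hydrolysis) under neutral conditions leaves the methylene lactone, the isobutyrate and the dienone intact.

**Compound list**
1 | 4-methoxybenzyl alcohol | COc1ccc(CO)cc1 | starting material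
2 | 2,3-dibromoprop-1-ene | BrCC(Br)=C | starting material
3 | 1-{[(2-bromoprop-2-en-1-yl)oxy]methyl}-4-methoxybenzene | COc1ccc(COCC(Br)=C)cc1 | intermediate
4 | ethynyltrimethylsilane | C#C[Si](C)(C)C | starting material
5 | trimethyl(3-{[(4-methoxyphenyl)methoxy]methyl}but-3-en-1-yn-1-yl)silane | COc1ccc(COCC(=C)C#C[Si](C)(C)C)cc1 | intermediate
6 | 1-methoxy-4-{[(2-methylidenebut-3-yn-1-yl)oxy]methyl}benzene | COc1ccc(COCC(=C)C#C)cc1 | intermediate
7 | (R)-lactic acid | C[C@@H](O)C(=O)O | starting material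
8 | pivalaldehyde (2,2-dimethylpropanal) | CC(C)(C)C=O | starting material
9 | (2R,5R)-2-tert-butyl-5-methyl-1,3-dioxolan-4-one (tert-butyl and methyl cis) | CC(C)(C)[C@H]1OC(=O)[C@@H](C)O1 | intermediate
10 | 1-bromo-3-methylbut-2-ene (prenyl bromide) | CC(C)=CCBr | starting material
11 | lithium (2R)-2-tert-butyl-5-methyl-1,3-dioxol-4-olate (lithium enolate of 9) | CC(C)(C)[C@H]1OC(O[Li])=C(C)O1 | intermediate
12 | (2R,5S)-2-tert-butyl-5-methyl-5-(3-methylbut-2-en-1-yl)-1,3-dioxolan-4-one | CC(C)(C)[C@H]1OC(=O)[C@](C)(CC=C(C)C)O1 | intermediate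
13 | (2S)-2-hydroxy-N-methoxy-N,2,5-trimethylhex-4-enamide | CON(C)C(=O)[C@](C)(CC=C(C)C)O | intermediate
14 | (3-{[(4-methoxyphenyl)methoxy]methyl}but-3-en-1-yn-1-yl)lithium (lithium acetylide of 6) | COc1ccc(COCC(=C)C#C[Li])cc1 | intermediate
15 | (6S)-6-hydroxy-1-[(4-methoxyphenyl)methoxy]-6,9-dimethyl-2-methylidenedec-8-en-3-yn-5-one | COc1ccc(COCC(=C)C#CC(=O)[C@](C)(CC=C(C)C)O)cc1 | intermediate
16 | (2S)-5-{3-[(4-methoxyphenyl)methoxy]prop-1-en-2-yl}-2-methyl-2-(3-methylbut-2-en-1-yl)furan-3(2H)-one | COc1ccc(COCC(=C)C2=CC(=O)[C@](C)(CC=C(C)C)O2)cc1 | intermediate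
17 | (2S)-2-[(5,5-dimethyl-1,2,4-trioxolan-3-yl)methyl]-5-{3-[(4-methoxyphenyl)methoxy]prop-1-en-2-yl}-2-methylfuran-3(2H)-one (ozonide of 16) | COc1ccc(COCC(=C)C2=CC(=O)[C@](C)(CC3OC(C)(C)OO3)O2)cc1 | intermediate
18 | 2-[(2S)-5-{3-[(4-methoxyphenyl)methoxy]prop-1-en-2-yl}-2-methyl-3-oxo-2,3-dihydrofuran-2-yl]acetaldehyde | COc1ccc(COCC(=C)C2=CC(=O)[C@](C)(CC=O)O2)cc1 | intermediate
19 | (E)-but-2-enal (crotonaldehyde) | C/C=C/C=O | starting material
20 | vinylmagnesium bromide | C=C[Mg]Br | starting material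
21 | rac-(4E)-hexa-1,4-dien-3-ol | C/C=C/C(O)C=C | intermediate
22 | (3S,4E)-hexa-1,4-dien-3-ol | C/C=C/[C@@H](O)C=C | intermediate
23 | 2-(bromomethyl)prop-2-enoic acid | OC(=O)C(=C)CBr | starting material
24 | 2-(bromomethyl)prop-2-enoyl bromide | BrC(=O)C(=C)CBr | intermediate
25 | (3S,4E)-hexa-1,4-dien-3-yl 2-(bromomethyl)prop-2-enoate | C/C=C/[C@@H](OC(=O)C(=C)CBr)C=C | intermediate
26 | (5R)-3-(bromomethyl)-5-[(1E)-prop-1-en-1-yl]furan-2(5H)-one | BrCC1=C[C@@H](/C=C/C)OC1=O | intermediate
27 | bromo{[(5R)-2-oxo-5-[(1E)-prop-1-en-1-yl]-2,5-dihydrofuran-3-yl]methyl}zinc | Br[Zn]CC1=C[C@@H](/C=C/C)OC1=O | intermediate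
28 | (4R,5R)-4-[(1S)-1-hydroxy-2-[(2S)-5-{3-[(4-methoxyphenyl)methoxy]prop-1-en-2-yl}-2-methyl-3-oxo-2,3-dihydrofuran-2-yl]ethyl]-3-methylidene-5-[(1E)-prop-1-en-1-yl]oxolan-2-one (6R,7R,8S,10S) | C=C1C(=O)O[C@H](/C=C/C)[C@H]1[C@@H](O)C[C@]2(C)OC(=CC2=O)C(=C)COCc3ccc(OC)cc3 | intermediate
29 | 2-methylpropanoic acid (isobutyric acid) | CC(C)C(=O)O | starting material
30 | (1R)-2-[(2S)-5-{3-[(4-methoxyphenyl)methoxy]prop-1-en-2-yl}-2-methyl-3-oxo-2,3-dihydrofuran-2-yl]-1-[(2R,3R)-4-methylidene-5-oxo-2-[(1E)-prop-1-en-1-yl]oxolan-3-yl]ethyl 2-methylpropanoate (6R,7R,8R,10S) | C=C1C(=O)O[C@H](/C=C/C)[C@H]1[C@H](OC(=O)C(C)C)C[C@]2(C)OC(=CC2=O)C(=C)COCc3ccc(OC)cc3 | intermediate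
31 | [(2Z,4R,8R,9R,11S)-2-{[(4-methoxyphenyl)methoxy]methyl}-11-methyl-7-methylidene-6,12-dioxo-5,14-dioxatricyclo[9.2.1.0(4,8)]tetradeca-1(13),2-dien-9-yl] 2-methylpropanoate | C=C1C(=O)O[C@@H]2/C=C(/COCc4ccc(OC)cc4)C3=CC(=O)[C@](C)(C[C@@H](OC(=O)C(C)C)[C@@H]12)O3 | intermediate
32 | [(2Z,4R,8R,9R,11S)-2-(hydroxymethyl)-11-methyl-7-methylidene-6,12-dioxo-5,14-dioxatricyclo[9.2.1.0(4,8)]tetradeca-1(13),2-dien-9-yl] 2-methylpropanoate | C=C1C(=O)O[C@@H]2/C=C(/CO)C3=CC(=O)[C@](C)(C[C@@H](OC(=O)C(C)C)[C@@H]12)O3 | target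

**Totals**
Total step count: 17.
Longest linear sequence: 10 steps (steps 4, 5, 6, 7, 8, 9, 14, 15, 16, 17 from (R)-lactic acid; the enyne branch through steps 1, 2, 3, 7, 8, 9, 14–17 is also 10; the butenolide branch is 8).

**The three steps most likely to fail**

Step 16, the macrocyclic metathesis, is the most exposed step. It must form a trisubstituted, dienone-conjugated alkene inside a strained nine-membered ring, and the 1,1-disubstituted C4 alkene is a poor partner, so oligomers or recovered triene are possible. The fallback changes the order of ring closure and inversion so that the metathesis runs on a different substrate. It sets out from 28, where the small free C8 hydroxyl replaces the bulky ester next to the folding chain. The same catalyst in dilute toluene closes 28 to the macrocyclic (8S)-alcohol F1. Mitsunobu esterification of F1 with 29 (PPh3, DIAD) then inverts C8 on the ring, and the route is rejoined at 31.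

Step 15, the Mitsunobu inversion, acts on a hindered secondary carbinol whose neighbouring C7–H is allylic. E2 elimination to a diene, or lactone migration to the C8 oxygen, may compete with substitution. The fallback replaces SN2 inversion by an oxidation–reduction sequence and sets out from 28. Dess–Martin periodinane buffered with NaHCO3 gives the C8 ketone F2. Reagent-controlled reduction of F2 with catecholborane and the (S)-Me-CBS oxazaborolidine at −78 °C gives the (8R)-alcohol F3. Acylation of F3 with isobutyric anhydride, Et3N and DMAP returns to the route at 30.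

Step 9, the ozonolysis, has to discriminate the prenyl alkene from the cross-conjugated diene, the furanone enol ether and the anisyl ring. The product is a β-oxygenated aldehyde that can eliminate. The fallback unmasks the aldehyde carbon before any of the competing groups exist and sets out from 13. Ozonolysis of 13 in CH2Cl2/MeOH, Me2S work-up and HC(OMe)3 with PPTS in the same flask give the dimethyl acetal F4. Addition of the lithium acetylide 14, as in step 7, gives the hydroxy ynone acetal F5. Et2NH in EtOH cyclises F5 to the furanone acetal F6. Hydrolysis of F6 with PPTS in wet acetone returns to the route at 18.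

**Further compounds**
F1 | step 16 | (2Z,4R,8R,9S,11S)-9-hydroxy-2-{[(4-methoxyphenyl)methoxy]methyl}-11-methyl-7-methylidene-5,14-dioxatricyclo[9.2.1.0(4,8)]tetradeca-1(13),2-diene-6,12-dione | C=C1C(=O)O[C@@H]2/C=C(/COCc4ccc(OC)cc4)C3=CC(=O)[C@](C)(C[C@H](O)[C@@H]12)O3
F2 | step 15 | (4S,5R)-4-{[(2S)-5-{3-[(4-methoxyphenyl)methoxy]prop-1-en-2-yl}-2-methyl-3-oxo-2,3-dihydrofuran-2-yl]acetyl}-3-methylidene-5-[(1E)-prop-1-en-1-yl]oxolan-2-one | C=C1C(=O)O[C@H](/C=C/C)[C@H]1C(=O)C[C@]2(C)OC(=CC2=O)C(=C)COCc3ccc(OC)cc3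
F3 | step 15 | (4R,5R)-4-[(1R)-1-hydroxy-2-[(2S)-5-{3-[(4-methoxyphenyl)methoxy]prop-1-en-2-yl}-2-methyl-3-oxo-2,3-dihydrofuran-2-yl]ethyl]-3-methylidene-5-[(1E)-prop-1-en-1-yl]oxolan-2-one | C=C1C(=O)O[C@H](/C=C/C)[C@H]1[C@H](O)C[C@]2(C)OC(=CC2=O)C(=C)COCc3ccc(OC)cc3
F4 | step 9 | (2S)-2-hydroxy-N,4,4-trimethoxy-N,2-dimethylbutanamide | CON(C)C(=O)[C@](C)(CC(OC)OC)O
F5 | step 9 | (6S)-6-hydroxy-8,8-dimethoxy-1-[(4-methoxyphenyl)methoxy]-6-methyl-2-methylideneoct-3-yn-5-one | COc1ccc(COCC(=C)C#CC(=O)[C@](C)(CC(OC)OC)O)cc1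
F6 | step 9 | (2S)-2-(2,2-dimethoxyethyl)-5-{3-[(4-methoxyphenyl)methoxy]prop-1-en-2-yl}-2-methylfuran-3(2H)-one | COc1ccc(COCC(=C)C2=CC(=O)[C@](C)(CC(OC)OC)O2)cc1
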